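The runs stem from a simulated flask with made-up constants; scatter was added.

I decided to count the catalyst that the impurity leaves over, not the catalyst charged.

| flask | substrate | free catalyst | impurity | remark |
|---|---|---|---|---|
| violet | 0.23 M | 6 mM | 4 mM | run made earlier |
| teal | 0.23 M | 24 mM | 4 mM | run made earlier |
| green | 0.12 M | 12 mM | 4 mM | run made earlier |
| flask | 0.23 M | 12 mM | 4.0 mM |  |

| run | time / h | target / % | substrate / % |
|---|---|---|---|
| violet | 1.33 | 0 | 87 |
| violet | 3.00 | 0 | 75 |
| violet | 6.00 | 3 | 61 |
| violet | 10.0 | 6 | 52 |
| teal | 1.33 | 7 | 80 |
| teal | 3.00 | 13 | 66 |
| teal | 6.00 | 23 | 45 |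
| teal | 10.0 | 36 | 34 |
| green | 2.50 | 5 | 76 |
| green | 5.00 | 9 | 58 |
| green | 8.00 | 15 | 51 |
| green | 10.0 | 17 | 46 |

(readings scatter by 1.5 percentage points)

* factor on the rate of making target when 20% of the substrate are converted if free catalyst is charged twice over
* factor on the rate when 20% of the substrate are converted if free catalyst is charged at 1.2 mM instead

- what has gone from substrate into another species counts as reacted, even if it can come back

For the flask, 12 mM of free catalyst less 4.0 mM of impurity leaves 8.00 mM, and this difference, free catalyst charged minus impurity charged, I called the working catalyst. I assumed that each impurity removes one catalyst, which makes impurity the limiting reagent of the poisoning in the flask.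

I then ordered the events by time. In the teal run, target already read 7% at 1.33 h and showed no lag, so I put the poisoning first, ended before that reading. Substrate loss came next, over hours: by 10.0 h the violet run had lost 110 mM of substrate, far more than its 6 mM of catalyst, so most of it had gone somewhere other than the catalyst. Target built up alongside that loss: the teal run read 36% at 10.0 h, less than the substrate it had lost. Across that slow stretch I froze the working catalyst as a constant.

The teal reading of 23% at 6.00 h, scaled to the violet run, gave 2.30% by working catalyst and 5.75% by charge; the violet run read 3%, with a scatter of 1.5 percentage points. At 20% conversion, flasks charged with 0.23 M of substrate hold the same substrate whatever their catalyst charge, so I took the rate there as proportional to working catalyst. Doubling the charge then gave me 2.50. At 1.2 mM the difference is −2.80 mM, because the impurity exceeds that catalyst charge, so I reckoned with no working catalyst there and put the factor close to zero.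

The forecast gave 2.4 (2 to 2.9) on doubling, a little below my 2.50, and 0.02 (0 to 0.08) at 1.2 mM, the latter with the remark “Reversible poisoning could leave a few percent”.

The simulation gave 2.51 on doubling and 1.42 × 10⁻⁵ at 1.2 mM, the latter far below the forecast's factor.

    substrate + free catalyst ⇌ catalyst intermediate (K = 4.70 L mol⁻¹, k = 0.00108 L mol⁻¹ s⁻¹)
    substrate ⇌ dormant form (K = 0.960, k = 2.97 × 10⁻⁵ s⁻¹)
    catalyst intermediate → free catalyst + target (k = 0.00119 s⁻¹)
    free catalyst + impurity → spent catalyst (k = 0.642 L mol⁻¹ s⁻¹)

The poisoning step runs one way, and at 12.0 h the flask held spent catalyst at 33.3% of the catalyst charged, with impurity at 0% of its own charge. Working catalyst is 66.7% of the flask's charge, and free catalyst at 62.0% plus catalyst intermediate at 4.71% came to 66.7%. In the flask charged at 1.2 mM, working catalyst reckons to −2.80 mM, and the rate there at 20% conversion stood at 1.42 × 10⁻⁵ of this flask's.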